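**Retrosynthetic overview**
- Ring B (the pyranone) is closed last, at O1–C8a: the C2 hydroxyl adds 6-endo to C3 of a 2-acyl-1,4-benzoquinone, and tautomerisation returns ring A as the 5,8-hydroquinone.
- Ring A is bought as 2,5-dimethoxybenzaldehyde; its quinone and the C4 ketone are unmasked together from a hydroquinone dimethyl ether and a dithiane.
- Key bond C4–C3: the lithiated aryl dithiane (acyl anion equivalent of C4) opens the epoxide terminus of (S)-epichlorohydrin, and the chlorohydrin alkoxide re-closes to a new epoxide.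
- Bond C1'–C2': that epoxide is opened in the same flask by (Z)-hexadec-11-enylmagnesium bromide with CuI; the Z-alkene is bought.
- The only stereocentre (C2, R) is the carbon of (S)-epichlorohydrin; its C–O bond is never broken.

Assumption: (11Z)-hexadec-11-en-1-ol (a bulk moth-pheromone component) and enantiopure epichlorohydrin count as cheap commercial materials. Ring A is the benzene ring, ring B the pyranone ring, and chromanone numbering is used.

**Step 1**
Reactants: 1 2,5-dimethoxybenzaldehyde
Product: 2 2-(2,5-dimethoxyphenyl)-1,3-dithiane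
Conditions: HS(CH2)3SH (1.1 equiv), BF3·OEt2 (10 mol %), CH2Cl2, 0 °C → rt
Reagents that add atoms: propane-1,3-dithiol, SCCCS
Why: Lewis-acid-catalysed dithioacetalisation of an aryl aldehyde (Corey–Seebach dithiane formation) is near-quantitative and turns the formyl carbon into one that can be deprotonated; no stereocentre is involved.

**Step 2**
Reactants: 3 (11Z)-hexadec-11-en-1-ol
Product: 4 (11Z)-1-bromohexadec-11-ene
Conditions: CBr4, PPh3, CH2Cl2, 0 °C → rt
Reagents that add atoms: carbon tetrabromide, BrC(Br)(Br)Br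
Why: The Appel reaction replaces the primary hydroxyl by bromide through SN2 on the alkoxyphosphonium salt under neutral conditions, so the remote Z-alkene is neither isomerised nor hydrobrominated.

**Step 3**
Reactants: 2 2-(2,5-dimethoxyphenyl)-1,3-dithiane; 5 (S)-epichlorohydrin [(2S)-2-(chloromethyl)oxirane]; 4 (11Z)-1-bromohexadec-11-ene
Product: 10 (2R,14Z)-1-[2-(2,5-dimethoxyphenyl)-1,3-dithian-2-yl]nonadec-14-en-2-ol, via lithiated dithiane 6 (not isolated), via lithium chlorohydrinate 7 (not isolated), via dithianyl epoxide 8 (not isolated), via alkenylmagnesium bromide 9 (not isolated)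
Conditions: 2, n-BuLi, THF, −78 → −20 °C; 5 (0.95 equiv), −78 °C → rt; then 9 (1.5 equiv, from 4 and Mg, THF), CuI (10 mol %), −40 → 0 °C; H2O/NH4Cl work-up
Reagents that add atoms: none
Why: Corey–Seebach acyl-anion chemistry run as a one-flask linchpin coupling: anion 6 opens the epoxide terminus of 5 in preference to displacing chloride, alkoxide 7 closes onto CH2Cl to give epoxide 8, and the CuI-catalysed Grignard opening at the free terminus adds the chain, so the untouched (S)-centre of 5 becomes the (2R)-carbinol of 10 only through a change of CIP priorities.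

**Step 4**
Reactants: 10 (2R,14Z)-1-[2-(2,5-dimethoxyphenyl)-1,3-dithian-2-yl]nonadec-14-en-2-ol
Product: 14 (2R)-2-[(12Z)-heptadec-12-en-1-yl]-5,8-dihydroxy-2,3-dihydro-4H-chromen-4-one, via hydroxy ketone 11 (not isolated), via acylquinone 12 (not isolated), via chromanetrione 13 (not isolated)
Conditions: (NH4)2Ce(NO3)6 (9 equiv, in portions), MeCN/H2O 4:1, 0 °C → rt, 30 min; then aq Na2S2O4, EtOAc, rt, under Ar
Reagents that add atoms: water, O
Why: Proposed new method: tetravalent cerium in aqueous MeCN is the standard reagent both for oxidative dithiane hydrolysis and for oxidative demethylation of 1,4-dimethoxyarenes (ipso attack of water, loss of methanol), so 10 should give ketone 11 and then acylquinone 12, whose C3 is activated by two carbonyls and placed for a 6-endo oxa-Michael addition of the secondary alcohol (closest known reaction types: addition of O-, N- and S-nucleophiles to C3 of 2-acyl-1,4-benzoquinones, and cyclisation of hydroxyalkyl quinones to chromans); tautomerisation gives the hydroquinone, excess oxidant takes it to trione 13, Na2S2O4 reduces 13 to 14, and the (R)-configuration is retained because the C2–O bond is never broken.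

**Compound list**
1 | 2,5-dimethoxybenzaldehyde | COc1ccc(OC)c(C=O)c1 | starting material
2 | 2-(2,5-dimethoxyphenyl)-1,3-dithiane | COc1ccc(OC)c(c1)C1SCCCS1 | intermediate
3 | (11Z)-hexadec-11-en-1-ol | CCCC/C=C\CCCCCCCCCCO | starting material
4 | (11Z)-1-bromohexadec-11-ene | CCCC/C=C\CCCCCCCCCCBr | intermediate
5 | (2S)-2-(chloromethyl)oxirane, (S)-epichlorohydrin | ClC[C@@H]1CO1 | starting material
6 | [2-(2,5-dimethoxyphenyl)-1,3-dithian-2-yl]lithium | COc1ccc(OC)c(c1)C1([Li])SCCCS1 | intermediate
7 | lithium (2S)-1-chloro-3-[2-(2,5-dimethoxyphenyl)-1,3-dithian-2-yl]propan-2-olate | ClC[C@@H](O[Li])CC1(SCCCS1)c1cc(OC)ccc1OC | intermediate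
8 | 2-(2,5-dimethoxyphenyl)-2-{[(2S)-oxiran-2-yl]methyl}-1,3-dithiane | C1[C@@H](O1)CC2(SCCCS2)c3cc(OC)ccc3OC | intermediate
9 | [(11Z)-hexadec-11-en-1-yl]magnesium bromide | CCCC/C=C\CCCCCCCCCC[Mg]Br | intermediate
10 | (2R,14Z)-1-[2-(2,5-dimethoxyphenyl)-1,3-dithian-2-yl]nonadec-14-en-2-ol | CCCC/C=C\CCCCCCCCCCC[C@@H](O)CC1(SCCCS1)c1cc(OC)ccc1OC | intermediate
11 | (3R,15Z)-1-(2,5-dimethoxyphenyl)-3-hydroxyicos-15-en-1-one | CCCC/C=C\CCCCCCCCCCC[C@@H](O)CC(=O)c1cc(OC)ccc1OC | intermediate
12 | 2-[(3R,15Z)-3-hydroxyicos-15-enoyl]cyclohexa-2,5-diene-1,4-dione | CCCC/C=C\CCCCCCCCCCC[C@@H](O)CC(=O)C1=CC(=O)C=CC1=O | intermediate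
13 | (2R)-2-[(12Z)-heptadec-12-en-1-yl]-2,3-dihydro-4H-chromene-4,5,8-trione | CCCC/C=C\CCCCCCCCCCC[C@@H]1CC(=O)C2=C(O1)C(=O)C=CC2=O | intermediate
14 | (2R)-2-[(12Z)-heptadec-12-en-1-yl]-5,8-dihydroxy-2,3-dihydro-4H-chromen-4-one (CNP0081592.1) | CCCC/C=C\CCCCCCCCCCC[C@@H]1CC(=O)c2c(O)ccc(O)c2O1 | target

**Totals**
Total step count: 4. Longest linear sequence: 3 steps (steps 1, 3, 4 or steps 2, 3, 4).

**Steps most likely to fail**

Step 4 (oxidative cascade) is the most likely to fail. Water or oxidised sulfur fragments may add to acylquinone 12 faster than the internal hydroxyl, or the alkene may suffer under excess oxidant. The fallback separates oxidation from ring closure; it sets out from 10 and comes back to the route at 12. Silylation of 10 (TBSCl, imidazole, DMF) gives tert-butyl({(2R,14Z)-1-[2-(2,5-dimethoxyphenyl)-1,3-dithian-2-yl]nonadec-14-en-2-yl}oxy)dimethylsilane F1. Oxidation with (NH4)2Ce(NO3)6 in MeCN/H2O at 0 °C then gives 2-[(3R,15Z)-3-(tert-butyldimethylsilyloxy)icos-15-enoyl]cyclohexa-2,5-diene-1,4-dione F2, which has no internal nucleophile and can be purified. HF·pyridine in dry MeCN at 0 °C releases 12 under anhydrous acidic conditions where only the internal hydroxyl can add. Ag2O then brings all material to trione 13, and Na2S2O4 gives 14.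

Step 3 (three-component coupling) is next. Anion 6 may partly displace chloride directly, which erodes the enantiomeric purity, or ring closure of 7 may be incomplete before the Grignard reagent is added. The fallback reverses the order of the two bond formations and purifies after each; it sets out from 4 and comes back to the route at 10. Grignard reagent 9 (from 4) with (R)-epichlorohydrin (ClC[C@H]1CO1) and CuI (10 mol %) in THF at −40 °C gives (2R,14Z)-1-chlorononadec-14-en-2-ol F3. Powdered NaOH in Et2O closes it to (2R)-2-[(12Z)-heptadec-12-en-1-yl]oxirane F4. Anion 6 (from 2 and n-BuLi, THF, −78 °C → rt) opens F4 at its terminal carbon and gives 10 with the same (2R)-configuration.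

Step 2 (Appel bromination) is the least risky of the three. Triphenylphosphine oxide may be hard to remove from the greasy bromide, and traces of HBr could touch the Z-alkene. The fallback activates the alcohol as a sulfonate instead; it sets out from 3 and comes back to the route at 4. MsCl and Et3N in CH2Cl2 at 0 °C give (11Z)-hexadec-11-en-1-yl methanesulfonate F5, and LiBr in refluxing acetone converts it to 4 by SN2.

**Further compounds**
F1 | step 4 | tert-butyl({(2R,14Z)-1-[2-(2,5-dimethoxyphenyl)-1,3-dithian-2-yl]nonadec-14-en-2-yl}oxy)dimethylsilane | CCCC/C=C\CCCCCCCCCCC[C@@H](O[Si](C)(C)C(C)(C)C)CC1(SCCCS1)c1cc(OC)ccc1OC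
F2 | step 4 | 2-[(3R,15Z)-3-(tert-butyldimethylsilyloxy)icos-15-enoyl]cyclohexa-2,5-diene-1,4-dione | CCCC/C=C\CCCCCCCCCCC[C@@H](O[Si](C)(C)C(C)(C)C)CC(=O)C1=CC(=O)C=CC1=O
F3 | step 3 | (2R,14Z)-1-chlorononadec-14-en-2-ol | CCCC/C=C\CCCCCCCCCCC[C@@H](O)CCl
F4 | step 3 | (2R)-2-[(12Z)-heptadec-12-en-1-yl]oxirane | CCCC/C=C\CCCCCCCCCCC[C@@H]1CO1
F5 | step 2 | (11Z)-hexadec-11-en-1-yl methanesulfonate | CCCC/C=C\CCCCCCCCCCOS(C)(=O)=O
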